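Over its first hours the summer run does something odd, and the new flask differs from it in the charge of starting material as well as in time.

- summer: starting material 0.55 M; solid reagent 1.5 equiv; protic impurity 0.22 M; free catalyst 1 mol%; run made earlier
- flask: starting material 1.1 M; solid reagent 1.50 equiv; protic impurity 0.220 M; free catalyst 1 mol%; time 25 h

summer run (percent of the starting material charged)

| time / h | starting material / % | target / % | catalyst intermediate C / % |
|---|---|---|---|
| 3.00 | 57.4 | 2.9 | 0 |
| 6.00 | 52.1 | 5.1 | 0.3 |
| 10.0 | 46.2 | 8.4 | 0 |
| 12.0 | 43.6 | 10.1 | 0.7 |
| 15.0 | 41.8 | 12.9 | 0.2 |

(readings scatter by 0.5 percentage points)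

- as a solid, counted per litre of solution: solid reagent
- at the start none of the solid reagent is in solution
- no earlier run changes the charge of free catalyst; that part of a forecast is a guess

- where most of what was charged as starting material, at 25 h is found (starting material / target / catalyst intermediate C)
- the largest share itself, whichever of these holds it, in percent of the starting material charged

By 3.00 h the summer run has lost 42.6% of its starting material, yet it shows 2.9% target. That gap lies close to the protic impurity's 40.0% of the charge, so I read it as a one-to-one quench with the impurity as limiting reagent. Target then climbs at a turnover frequency of 0.833 h⁻¹, but in the summer run starting material plus target still slips 5.6 percentage points by 15.0 h.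

Taking that slip as second-order, I divide its hourly rate by the charge of starting material and by the starting-material shares at the two ends of the stretch. This gives 0.0354 M⁻¹ h⁻¹, the side-loss coefficient, a reading with the scatter of its readings.

For the new flask I reckon that the quench leaves 80.0% and that turnover, assumed to keep the same frequency, takes 20.8%. Side loss is the coefficient times charge, time, starting share and end share, so the end share must be put back in until it stands:

| Round | Side loss | Starting material left |
|---|---|---|
| first | none | 59.2% |
| second | 46.0% | 13.1% |
| limit | 25.9% | 33.3% |

The forecast says starting material at 55%, “still the largest share”.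

The flask gives starting material at 32.3%, with homo dimer at 23.7%. Put back into the side-loss term, 32.3% gives 25.1%.

    starting material + catalyst intermediate B → catalyst intermediate C (k = 10.7 M⁻¹ h⁻¹)
    2 starting material → homo dimer (k = 0.0143 M⁻¹ h⁻¹)
    partner + free catalyst → catalyst intermediate A (k = 19.1 M⁻¹ h⁻¹)
    solid reagent ⇌ partner, rate k4*(cs4 - [partner]) while solid is left; crystals form when [partner] > cs4 (solubility = 0.0750 M, k = 1.30 h⁻¹)
    catalyst intermediate A → by-product + catalyst intermediate B (k = 301 h⁻¹)
    starting material + protic impurity → quenched substrate (k = 2.93 M⁻¹ h⁻¹)
    catalyst intermediate C → free catalyst + target (k = 24.0 h⁻¹)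

For the neighbour at 1.7 mol%, the same coefficient gives target 35.4% and starting material 25.1%, so target leads. Computed, that flask holds 37.4% target and 22.4% starting material.

(The numbers in the tables are calculated from invented constants; noise was put on by code.)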